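**Retrosynthetic overview**

1. The strategy rests on the skipped diene C10(=CH2)–C1(H)–C2=C3 that stops at the fully substituted C4 of the cis-fused five/seven-membered (hydroazulene) core. It is the footprint of a 7-exo Heck closure (C1–C10) of a 2-bromo-1-alkene onto a C1=C2 cyclopentene, followed by β-hydride loss towards C3.
2. The Heck precursor is cut at C5–C6 into an allylindium made from a 4-bromocyclopentene (five-membered ring by ring-closing metathesis of (S)-linalool, which supplies C4) and an α-branched aldehyde carrying C6–C15 and the vinyl bromide.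
3. The aldehyde comes from an oxazolidinone enolate alkylation (C7) with 3-bromobut-3-enyl triflate. Its acyl chain comes from desymmetrised 3-methylglutaric anhydride (C11), an isobutenyl Grignard acylation and an oxazaborolidine enone reduction (C13).
4. Ring order: five-membered ring first (metathesis), seven-membered ring last (Heck). C6 is then set by oxidation and bulky-hydride reduction, with the side-chain acetate installed at the ketone stage.

Key step: step 16

Remark: dictyol numbering is used throughout (C1/C5 ring fusion, C2=C3, C4 carbinol, C6 carbinol, C7, C8, C9, C10 exo-methylene carbon, side chain C11–C15; α is the face of H1 and H5). The C6 configuration of adduct 24 is drawn as the chair-transition-state isomer, and its C6 epimer would converge at ketone 26.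

**Route**

Step 1
Reactants: 1 (S)-(+)-linalool
Product: 2 (S)-1-methylcyclopent-2-en-1-ol
Conditions: second-generation Grubbs catalyst RuCl2(=CHPh)(PCy3)(H2IMes) (0.5 mol%), CH2Cl2, 40 °C
Reagents that add atoms: none
Why: Ring-closing metathesis between the vinyl group and the trisubstituted alkene closes the cyclopentene with loss of volatile 2-methylpropene and leaves the carbinol stereocentre (the future C4) untouched.

Step 2
Reactants: 2 (S)-1-methylcyclopent-2-en-1-ol
Product: 3 (S)-tert-butyldimethyl[(1-methylcyclopent-2-en-1-yl)oxy]silane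
Conditions: TBSOTf, 2,6-lutidine, CH2Cl2, −78 to 0 °C
Reagents that add atoms: tert-butyldimethylsilyl triflate, CC(C)(C)[Si](C)(C)OS(=O)(=O)C(F)(F)F
Why: A silyl triflate with a hindered base silylates the tertiary allylic alcohol under non-ionising conditions and installs the bulky group that later differentiates the two faces of the ring.

Step 3
Reactants: 3 (S)-tert-butyldimethyl[(1-methylcyclopent-2-en-1-yl)oxy]silane
Product: 4 (1S)-4-bromo-1-methylcyclopent-2-en-1-yl tert-butyldimethylsilyl ether (bromide epimers; used crude)
Conditions: NBS, AIBN (5 mol%), PhCF3, 80 °C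
Reagents that add atoms: N-bromosuccinimide, O=C1CCC(=O)N1Br
Why: Wohl–Ziegler bromination can abstract hydrogen only from the single allylic CH2 (the other allylic position is quaternary), and every bromide regio- and stereoisomer of the resulting allyl radical converges on the same allylindium in step 15.

Step 4
Reactants: 5 3-methylglutaric anhydride
Product: 6 (R)-5-methoxy-3-methyl-5-oxopentanoic acid
Conditions: (DHQ)2AQN (10 mol%), MeOH (10 equiv), Et2O, −40 °C
Reagents that add atoms: methanol, CO
Why: In this cinchona-alkaloid-catalysed desymmetrising alcoholysis the quinine-derived bis-alkaloid acts as a chiral general base and should direct methanol to one enantiotopic carbonyl to set C11; the quinidine-derived pseudoenantiomer would serve if the opposite sense were found.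

Step 5
Reactants: 6 (R)-5-methoxy-3-methyl-5-oxopentanoic acid
Product: 7 methyl (S)-5-chloro-3-methyl-5-oxopentanoate
Conditions: (COCl)2, DMF (cat.), CH2Cl2, 0 °C to rt
Reagents that add atoms: oxalyl chloride, ClC(=O)C(=O)Cl
Why: Acid chloride formation through the Vilsmeier intermediate is neutral enough to leave the methyl ester and the β-stereocentre alone (the descriptor changes only by priority).

Step 6
Reactants: 7 methyl (S)-5-chloro-3-methyl-5-oxopentanoate; 8 1-bromo-2-methylprop-1-ene
Product: 10 methyl (R)-3,7-dimethyl-5-oxooct-6-enoate, via Grignard reagent 9 (not isolated)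
Conditions: 8, Mg, THF, 40 °C; then added to 7, CuI (10 mol%), THF, −78 °C
Reagents that add atoms: none
Why: Copper-catalysed acylation of the alkenyl Grignard reagent by the acid chloride at −78 °C stops at the ketone and is much faster than attack on the methyl ester or conjugate addition to the β,β-disubstituted enone.

Step 7
Reactants: 10 methyl (R)-3,7-dimethyl-5-oxooct-6-enoate
Product: 11 methyl (3R,5R)-5-hydroxy-3,7-dimethyloct-6-enoate
Conditions: (S)-2-methyl-CBS-oxazaborolidine (20 mol%), catecholborane, toluene, −78 °C
Reagents that add atoms: none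
Why: In this Corey–Bakshi–Shibata reduction the alkenyl group acts as the large substituent, so the (S)-catalyst should deliver hydride to give the (R)-allylic alcohol (C13) under catalyst control, and the ester is inert to catecholborane at this temperature.

Step 8
Reactants: 11 methyl (3R,5R)-5-hydroxy-3,7-dimethyloct-6-enoate
Product: 12 methyl (3R,5R)-3,7-dimethyl-5-(triethylsilyloxy)oct-6-enoate
Conditions: TESCl, imidazole, DMF, 0 °C
Reagents that add atoms: chlorotriethylsilane, CC[Si](Cl)(CC)CC
Why: Prompt silylation blocks δ-lactonisation of the hydroxy ester and gives a silyl ether that can later be removed in the presence of the tertiary TBS ether.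

Step 9
Reactants: 12 methyl (3R,5R)-3,7-dimethyl-5-(triethylsilyloxy)oct-6-enoate
Product: 13 (3R,5R)-3,7-dimethyl-5-(triethylsilyloxy)oct-6-enoic acid
Conditions: LiOH, THF/MeOH/H2O, 0 °C to rt; AcOH to pH 5
Reagents that add atoms: lithium hydroxide (its oxygen becomes the acid OH), [Li+].[OH-]
Why: Saponification of the unhindered methyl ester with a weakly acidic work-up keeps the secondary triethylsilyl ether intact.

Step 10
Reactants: 13 (3R,5R)-3,7-dimethyl-5-(triethylsilyloxy)oct-6-enoic acid; 14 (R)-4-benzyloxazolidin-2-one
Product: 16 (R)-4-benzyl-3-[(3R,5R)-3,7-dimethyl-5-(triethylsilyloxy)oct-6-enoyl]oxazolidin-2-one, via mixed pivalic anhydride 15 (not isolated)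
Conditions: PivCl, Et3N, THF, −20 °C; then 14, LiCl, −20 °C to rt
Reagents that add atoms: none
Why: The mixed pivalic anhydride is attacked at the less hindered carbonyl by the lithium-chloride-activated oxazolidinone, which gives the imide without strong base.

Step 11
Reactants: 17 3-bromobut-3-en-1-ol
Product: 18 3-bromobut-3-enyl trifluoromethanesulfonate
Conditions: Tf2O, 2,6-lutidine, CH2Cl2, −78 °C; used at once
Reagents that add atoms: triflic anhydride, O=S(=O)(OS(=O)(=O)C(F)(F)F)C(F)(F)F
Why: O-sulfonylation of the primary alcohol gives an electrophile reactive enough to alkylate an enolate at −78 °C, where substitution is faster than elimination to the bromodiene.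

Step 12
Reactants: 16 (R)-4-benzyl-3-[(3R,5R)-3,7-dimethyl-5-(triethylsilyloxy)oct-6-enoyl]oxazolidin-2-one; 18 3-bromobut-3-enyl trifluoromethanesulfonate
Product: 20 (R)-4-benzyl-3-[(2R,3R,5R)-2-(3-bromobut-3-enyl)-3,7-dimethyl-5-(triethylsilyloxy)oct-6-enoyl]oxazolidin-2-one, via sodium Z-enolate 19 (not isolated)
Conditions: NaN(SiMe3)2, THF, −78 °C; then 18, −78 to −45 °C
Reagents that add atoms: none
Why: In this Evans alkylation the chelated Z-enolate is attacked by the triflate on the face opposite the benzyl group of the (R)-auxiliary, which sets C7 with the configuration required for the target.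

Step 13
Reactants: 20 (R)-4-benzyl-3-[(2R,3R,5R)-2-(3-bromobut-3-enyl)-3,7-dimethyl-5-(triethylsilyloxy)oct-6-enoyl]oxazolidin-2-one
Product: 21 (2R,3R,5R)-2-(3-bromobut-3-enyl)-3,7-dimethyl-5-(triethylsilyloxy)oct-6-en-1-ol
Conditions: LiBH4, H2O (1 equiv), Et2O, 0 °C
Reagents that add atoms: none
Why: Borohydride reduction of the exocyclic imide carbonyl releases the auxiliary and gives the primary alcohol without epimerising C7 or touching the vinyl bromide and the silyl ether.

Step 14
Reactants: 21 (2R,3R,5R)-2-(3-bromobut-3-enyl)-3,7-dimethyl-5-(triethylsilyloxy)oct-6-en-1-ol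
Product: 22 (2R,3R,5R)-2-(3-bromobut-3-enyl)-3,7-dimethyl-5-(triethylsilyloxy)oct-6-enal
Conditions: Dess–Martin periodinane, NaHCO3, CH2Cl2, 0 °C to rt; used at once
Reagents that add atoms: none
Why: Buffered Dess–Martin oxidation gives the α-branched aldehyde under neutral conditions that should not epimerise C7 or cleave the triethylsilyl ether.

Step 15
Reactants: 4 (1S)-4-bromo-1-methylcyclopent-2-en-1-yl tert-butyldimethylsilyl ether; 22 (2R,3R,5R)-2-(3-bromobut-3-enyl)-3,7-dimethyl-5-(triethylsilyloxy)oct-6-enal
Product: 24 (1R,2R,3R,5R)-2-(3-bromobut-3-enyl)-1-[(1R,5S)-5-(tert-butyldimethylsilyloxy)-5-methylcyclopent-2-en-1-yl]-3,7-dimethyl-5-(triethylsilyloxy)oct-6-en-1-ol, via allylindium dibromide 23 (not isolated)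
Conditions: In powder, DMF, 0 °C to rt (Barbier mode)
Reagents that add atoms: none
Why: In this indium-mediated Barbier allylation the metal sits on the less hindered ring carbon and the allyl unit adds to the aldehyde through its γ-terminus (the carbon next to the quaternary C4) in a closed transition state on the ring face trans to the bulky silyloxy group, which sets C5 and leaves the C1=C2 alkene in place, while the vinyl bromide and both silyl ethers are inert and the C6 configuration is immaterial because C6 is oxidised in step 17.

Step 16
Reactants: 24 homoallylic alcohol (Heck precursor)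
Product: 25 cis-fused hydroazulene with 10-exo-methylene and C2=C3 alkene (4β-methyl and 4α-OTBS and 6α-OH and 7β side chain bearing 13-OTES)
Conditions: Pd(OAc)2 (10 mol%), PPh3 (30 mol%), Ag2CO3 (2 equiv), MeCN, 80 °C
Reagents that add atoms: none
Why: Zerovalent palladium formed from Pd(OAc)2 and PPh3 inserts into the C10–Br bond, the alkenylpalladium adds syn across the C1=C2 alkene with C10 bonding to C1 and palladium moving to C2, and syn β-hydride loss then takes a hydrogen from C3 to release the C2=C3 alkene. The closest known reaction type is the intramolecular Heck cyclisation of a 2-bromo-1-alkene onto a cycloalkene with β-hydride elimination away from the new stereocentre. The seven-membered ring closes in the 7-exo-trig mode, because the five-atom tether C9–C8–C7–C6–C5 is anchored on the carbon next to C1 and an 8-endo attack on C2 would need a strained bridged arrangement. C1 is the only new stereocentre and is controlled by the tether, which hangs from C5 on the β face and can deliver C10 only to that face, so the ring fusion should come out cis with H1 and H5 both α. The step needs β-hydride loss towards C3 alone and no later alkene migration: H1 lies anti to palladium after the syn insertion, the fully substituted C4 stops chain walking, and Ag2CO3 removes bromide and takes up the acid so that the palladium hydride does not add back to the skipped diene.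

Step 17
Reactants: 25 cis-fused hydroazulene with 6α-OH
Product: 26 C6 ketone of the hydroazulene (4-OTBS and 13-OTES)
Conditions: Dess–Martin periodinane, NaHCO3, CH2Cl2, 0 °C to rt
Reagents that add atoms: none
Why: Buffered Dess–Martin oxidation converts the hindered secondary carbinol into the ketone without acid or base that could move the skipped diene or epimerise C5 and C7, and it erases the unwanted C6 configuration.

Step 18
Reactants: 26 C6 ketone (4-OTBS and 13-OTES)
Product: 27 13-hydroxy C6 ketone (4-OTBS)
Conditions: PPTS (cat.), MeOH, 0 °C to rt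
Reagents that add atoms: none
Why: Mild acid methanolysis cleaves the secondary allylic triethylsilyl ether much faster than the hindered tertiary tert-butyldimethylsilyl ether.

Step 19
Reactants: 27 13-hydroxy C6 ketone (4-OTBS)
Product: 28 13-acetoxy C6 ketone (4-OTBS)
Conditions: Ac2O, pyridine, DMAP (cat.), CH2Cl2, 0 °C
Reagents that add atoms: acetic anhydride, CC(=O)OC(C)=O
Why: The only free hydroxyl is acylated under DMAP catalysis at a temperature where the β-silyloxy ketone should neither enolise nor eliminate.

Step 20
Reactants: 28 13-acetoxy C6 ketone (4-OTBS)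
Product: 29 4-O-tert-butyldimethylsilyl ether of the target (6β-OH)
Conditions: LiBH(s-Bu)3 (L-Selectride, 1.2 equiv), THF, −78 °C; H2O
Reagents that add atoms: none
Why: The bulky trialkylborohydride should attack the C6 carbonyl from the convex α face of the cis-fused bicycle, the side of H5 and H7 and away from the β side chain on C7 and the β methyl on C4, which sets the 6β-hydroxyl, and at −78 °C the ketone is reduced ahead of the acetate.

Step 21
Reactants: 29 4-O-tert-butyldimethylsilyl ether of the target
Product: 30 CNP0209568.2
Conditions: TBAF, AcOH (1:1), THF, rt to 45 °C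
Reagents that add atoms: none
Why: Fluoride buffered with acetic acid removes the tertiary silyl ether without the basicity that would cleave or move the acetate and without the acidity that would ionise the tertiary allylic alcohol.

**Compound list**

1 | (S)-(+)-linalool | C=C[C@@](C)(O)CCC=C(C)C | starting material
2 | (S)-1-methylcyclopent-2-en-1-ol | C[C@@]1(O)C=CCC1 | intermediate
3 | (S)-tert-butyldimethyl[(1-methylcyclopent-2-en-1-yl)oxy]silane | C[C@@]1(O[Si](C)(C)C(C)(C)C)C=CCC1 | intermediate
4 | (1S)-4-bromo-1-methylcyclopent-2-en-1-yl tert-butyldimethylsilyl ether, bromide epimers | C[C@@]1(O[Si](C)(C)C(C)(C)C)C=CC(Br)C1 | intermediate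
5 | 3-methylglutaric anhydride | CC1CC(=O)OC(=O)C1 | starting material
6 | (R)-5-methoxy-3-methyl-5-oxopentanoic acid | COC(=O)C[C@H](C)CC(=O)O | intermediate
7 | methyl (S)-5-chloro-3-methyl-5-oxopentanoate | COC(=O)C[C@H](C)CC(Cl)=O | intermediate
8 | 1-bromo-2-methylprop-1-ene | CC(C)=CBr | starting material
9 | (2-methylprop-1-enyl)magnesium bromide | CC(C)=C[Mg]Br | intermediate
10 | methyl (R)-3,7-dimethyl-5-oxooct-6-enoate | COC(=O)C[C@H](C)CC(=O)C=C(C)C | intermediate
11 | methyl (3R,5R)-5-hydroxy-3,7-dimethyloct-6-enoate | COC(=O)C[C@H](C)C[C@H](C=C(C)C)O | intermediate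
12 | methyl (3R,5R)-3,7-dimethyl-5-(triethylsilyloxy)oct-6-enoate | COC(=O)C[C@H](C)C[C@H](C=C(C)C)O[Si](CC)(CC)CC | intermediate
13 | (3R,5R)-3,7-dimethyl-5-(triethylsilyloxy)oct-6-enoic acid | OC(=O)C[C@H](C)C[C@H](C=C(C)C)O[Si](CC)(CC)CC | intermediate
14 | (R)-4-benzyloxazolidin-2-one | O=C1OC[C@@H](Cc2ccccc2)N1 | starting material
15 | mixed pivalic anhydride of acid 13 | CC(C)(C)C(=O)OC(=O)C[C@H](C)C[C@H](C=C(C)C)O[Si](CC)(CC)CC | intermediate
16 | (R)-4-benzyl-3-[(3R,5R)-3,7-dimethyl-5-(triethylsilyloxy)oct-6-enoyl]oxazolidin-2-one | O=C1OC[C@@H](Cc2ccccc2)N1C(=O)C[C@H](C)C[C@H](C=C(C)C)O[Si](CC)(CC)CC | intermediate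
17 | 3-bromobut-3-en-1-ol | OCCC(Br)=C | starting material
18 | 3-bromobut-3-enyl trifluoromethanesulfonate | C=C(Br)CCOS(=O)(=O)C(F)(F)F | intermediate
19 | sodium Z-enolate of imide 16 | O=C1OC[C@@H](Cc2ccccc2)N1/C([O-])=C/[C@H](C)C[C@H](C=C(C)C)O[Si](CC)(CC)CC.[Na+] | intermediate
20 | (R)-4-benzyl-3-[(2R,3R,5R)-2-(3-bromobut-3-enyl)-3,7-dimethyl-5-(triethylsilyloxy)oct-6-enoyl]oxazolidin-2-one | O=C1OC[C@@H](Cc2ccccc2)N1C(=O)[C@H](CCC(Br)=C)[C@H](C)C[C@H](C=C(C)C)O[Si](CC)(CC)CC | intermediate
21 | (2R,3R,5R)-2-(3-bromobut-3-enyl)-3,7-dimethyl-5-(triethylsilyloxy)oct-6-en-1-ol | OC[C@H](CCC(Br)=C)[C@H](C)C[C@H](C=C(C)C)O[Si](CC)(CC)CC | intermediate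
22 | (2R,3R,5R)-2-(3-bromobut-3-enyl)-3,7-dimethyl-5-(triethylsilyloxy)oct-6-enal | O=C[C@H](CCC(Br)=C)[C@H](C)C[C@H](C=C(C)C)O[Si](CC)(CC)CC | intermediate
23 | allylindium dibromide from 4 (trivalent indium, simplified form of the sesquihalide) | C[C@@]1(O[Si](C)(C)C(C)(C)C)C=CC([In](Br)Br)C1 | intermediate
24 | (1R,2R,3R,5R)-2-(3-bromobut-3-enyl)-1-[(1R,5S)-5-(tert-butyldimethylsilyloxy)-5-methylcyclopent-2-en-1-yl]-3,7-dimethyl-5-(triethylsilyloxy)oct-6-en-1-ol (dictyol numbering: 4S,5R,6R,7R,11R,13R) | C=C(Br)CC[C@H]([C@H](C)C[C@H](C=C(C)C)O[Si](CC)(CC)CC)[C@@H](O)[C@H]1C=CC[C@]1(C)O[Si](C)(C)C(C)(C)C | intermediate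
25 | cis-fused hydroazulene: 10-exo-methylene, C2=C3, 4β-methyl-4α-OTBS, 6α-OH, 7β side chain with 13-OTES (1S,4S,5R,6R,7R,11R,13R) | C=C1CC[C@H]([C@H](C)C[C@H](C=C(C)C)O[Si](CC)(CC)CC)[C@@H](O)[C@H]2[C@@H]1C=C[C@]2(C)O[Si](C)(C)C(C)(C)C | intermediate
26 | C6 ketone of 25 (4-OTBS, 13-OTES) | C=C1CC[C@H]([C@H](C)C[C@H](C=C(C)C)O[Si](CC)(CC)CC)C(=O)[C@H]2[C@@H]1C=C[C@]2(C)O[Si](C)(C)C(C)(C)C | intermediate
27 | 13-hydroxy C6 ketone (4-OTBS) | C=C1CC[C@H]([C@H](C)C[C@H](C=C(C)C)O)C(=O)[C@H]2[C@@H]1C=C[C@]2(C)O[Si](C)(C)C(C)(C)C | intermediate
28 | 13-acetoxy C6 ketone (4-OTBS) | C=C1CC[C@H]([C@H](C)C[C@H](C=C(C)C)OC(C)=O)C(=O)[C@H]2[C@@H]1C=C[C@]2(C)O[Si](C)(C)C(C)(C)C | intermediate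
29 | 4-O-tert-butyldimethylsilyl ether of the target (6β-OH) | C=C1CC[C@H]([C@H](C)C[C@H](C=C(C)C)OC(C)=O)[C@H](O)[C@H]2[C@@H]1C=C[C@]2(C)O[Si](C)(C)C(C)(C)C | intermediate
30 | CNP0209568.2: cis-fused hydroazulene with 10-exo-methylene, C2=C3 and C14=C15 alkenes, 4α-OH, 6β-OH and 13-acetate (1S,4S,5R,6S,7R,11R,13R) | C=C1CC[C@H]([C@H](C)C[C@H](C=C(C)C)OC(C)=O)[C@H](O)[C@H]2[C@@H]1C=C[C@]2(C)O | target

**Step count**

Total: 21 steps. Longest linear sequence: 17 steps (5 to 30 through steps 4–10 and 12–21). The cyclopentene branch (steps 1–3) and the triflate (step 11) are convergent side branches.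

**Steps most likely to fail**

Step 15 (indium allylation). The allyl unit may transfer through the wrong terminus or to the α face of the ring, and the hindered partners may react slowly. The chair transition state leading to 24 also runs against the Felkin–Anh preference of the α-branched aldehyde. This mismatch may send material to the C6 epimer, which is harmless because it converges at 26, or to the wrong ring face, which is not. The fallback replaces the fluxional allylindium by an isolable allylboron reagent. It sets out from bromide 4. Miyaura-type borylation (B2pin2, KOAc, Pd2(dba)3 as a zerovalent palladium source, DMSO, 50 °C) should put boron on the ring carbon remote from the quaternary centre and mainly trans to the silyloxy group, giving the trans allyl pinacolboronate F1 after separation from its cis isomer. Heating F1 with aldehyde 22 (toluene, 60–80 °C, triethanolamine work-up) effects an allylboration that is strictly γ-selective and suprafacial through a closed chair. The bonding carbon (C5) and its face (the one that carried boron, trans to the silyloxy group) are then fixed by the reagent, and the route is rejoined at 24.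

Step 16 (Heck closure). The 7-exo insertion may be slow, allowing protodebromination or intermolecular coupling, and a palladium hydride may add back and move the exo-methylene or ring alkene. The fallback generates the same C10 alkenylpalladium by hydropalladation instead of oxidative addition, with no halide, base or silver. It sets out from 24. Dehydrobromination (LDA, 3 equiv, THF, −78 to −20 °C) gives the terminal alkyne F2. A hydridopalladium acetate catalyst (Pd2(dba)3·CHCl3 as a zerovalent palladium source, AcOH, P(o-Tol)3, benzene, 60 °C) then effects an Alder-ene-type enyne cycloisomerisation: H–Pd adds across the alkyne with palladium on C10, the C1=C2 alkene inserts, and β-hydride loss towards C3 regenerates the hydride. The route is rejoined at 25. This variant is less precedented for seven-membered rings and would not cure a failure of the insertion itself.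

Step 20 (ketone reduction). The hydride may approach from the β face, or be hindered on the α face by the C4 silyl ether, giving the wrong C6 epimer, and the acetate may be partly cleaved. The fallback uses hydroxyl-directed delivery and sets out from 28. Desilylation (HF·pyridine, THF/pyridine, 0 °C, kept cold to avoid dehydration) gives the β-hydroxy ketone F3. Evans–Saksena reduction (Me4NBH(OAc)3, MeCN/AcOH, −30 °C) then delivers hydride intramolecularly from boron bound to the α-oriented C4 hydroxyl. Attack is therefore on the α face and gives the 4,6-anti diol, which is the target, so the route is rejoined at 30.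

**Further compounds**

F1 | step 15 | (1S,4S)-trans-allyl pinacolboronate: 1-methyl-1-(tert-butyldimethylsilyloxy)-4-(pinacolboryl)cyclopent-2-ene, boron trans to the silyloxy group | C[C@@]1(O[Si](C)(C)C(C)(C)C)C=C[C@@H](B2OC(C)(C)C(C)(C)O2)C1
F2 | step 16 | terminal alkyne from dehydrobromination of 24 | C#CCC[C@H]([C@H](C)C[C@H](C=C(C)C)O[Si](CC)(CC)CC)[C@@H](O)[C@H]1C=CC[C@]1(C)O[Si](C)(C)C(C)(C)C
F3 | step 20 | 4-hydroxy-13-acetoxy C6 ketone (β-hydroxy ketone) | C=C1CC[C@H]([C@H](C)C[C@H](C=C(C)C)OC(C)=O)C(=O)[C@H]2[C@@H]1C=C[C@]2(C)O
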